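## Structural features

The target is a germacranolide-type bicycle: a ten-membered carbocycle (C1–C10) fused at C6–C7 to an α,β-unsaturated γ-lactone (C6–C7=C11–C12(=O)–O). The tetrasubstituted alkene C7=C11 carries the C13 acetoxymethyl group. The carbocycle holds two oxiranes, C1–C10 (with the C14 hydroxymethyl group on C10) and C4–C5 (with the C15 methyl group on C4), on either side of the Z alkene C2=C3, and a (2R)-2-methylbutanoate on C8. Of the seven stereocentres, C4, C5 and C6 are contiguous, C8 is separated from C6 only by the sp2 carbon C7, C1 and C10 form a pair, and the seventh sits in the acyl chain. The fragile elements are the two allylic oxiranes (the C4–O bond is tertiary and allylic), the acidic lactone γ-hydrogen at C6, which puts any leaving group on C5, C8 or C13 at risk of elimination through the dienolate, and two different esters. The real difficulty is closing the strained ten-membered ring while setting the C4/C5/C6 triad. The key step uses two facts: C6 is the γ-carbon of the butenolide ring and so the nucleophilic terminus of the corresponding 2-silyloxyfuran, and its neighbour C5 is an oxygen-bearing CH next to the tertiary C4–O centre, so C5 can be an α-alkoxy aldehyde that holds a metal between O5 and O4. The 4,5-oxirane has C3 and C6 cis and the 1,10-oxirane has C9 and C2 trans; this translates into a syn C4–O/C5–O aldol followed by one inversion at C5, and into a C1=C10 alkene with C14 cis to C2.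

## Logic of the disconnections

36 to 35: the C1–O and C10–O bonds of the second oxirane are cut. The free C14 hydroxyl of 35 directs a titanium–tartrate epoxidation, so the more exposed oxirane arrives last and under reagent control. The forward step must choose the C1=C10 face, leave C2=C3 and C7=C11 alone, and not open the existing oxirane.

35 to 34 to 33: the O–Si bond at C14 is cut, then the C5–O bond of the 4,5-oxirane, which leads to the syn diol 33. The oxirane oxygen is the C4 oxygen that is present from the first step. The forward cyclodehydration must activate only the secondary C5 hydroxyl, invert C5, and avoid ionisation at C4 and elimination across C5–C6.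

33 to 32 to 31 to 30: the C4 benzyl-type ether, the C13 acetate and the C13 silyl ether are exchanged. The order is chosen so that the fluoride and acylation steps precede oxirane formation. The forward steps need selective cleavage of the primary dimethylsilyl ether beside the diphenylsilyl ether, and selective acetylation of C13–OH beside the hindered C5–OH.

30 to 29: the C5–C6 bond is cut (key step). This removes the ring and two stereocentres at once and leaves a chain with three rigid units. The forward step must favour ring closure over oligomerisation and control both new centres.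

29 to 28: the furan O–Si bond is cut. The silyloxyfuran is made only in the last step before the ring closure. The forward step must remove the C6 hydrogen in the presence of a non-enolisable aldehyde without triggering an unchelated aldol.

28 to 27 to 26 + 7: the C2=C3 alkene is traced to an alkyne, and the C1–C2 bond is cut. This gives two fragments of similar size. The forward steps need a Z-selective partial reduction and retention of the C1=C10 geometry in the coupling.

7 to 5 (via 6) to 4 to 2 (via 3) to 1: the C5 aldehyde comes from a vinyl group, the C4 ether from the tertiary alcohol, and 4 from 2 by reductive opening. The tertiary C4–O bond is made in the enantioselective epoxidation of 1 and never broken. The tertiary oxygen is etherified before any glycol cleavage, so that only the terminal glycol of 6 is cut.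

26 to 25: the C7=C11 bond is cut. Ring-closing metathesis builds the tetrasubstituted butenolide without organometallic or palladium chemistry, which the iodoalkene would not survive. The forward step has to join two 1,1-disubstituted alkenes.

25 to 23 + 24, 23 to 22 to 21 to 20 + 10, and 10 to 9 to 8: the two ester C–O bonds and the C8 carbinol stereocentre are cut. C8 is set by reagent-controlled reduction of 22. The forward steps need selective acylation of the primary hydroxyl of 20 and no epimerisation of 24.

20 to 17 + 18 (via 19): the C7–C8 bond is cut. This gives an aldehyde and a three-carbon alkenyl anion that carries C6 and C7. The forward addition must tolerate the iodoalkene and the enolisable aldehyde.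

17 (via 16) to 15 to 14 to 11 + 12 (via 13): the C8 aldehyde comes from a terminal alkene, and the C9–C10 and C1–I bonds are cut. One anti-carbomagnesiation of 11 sets the C1=C10 geometry (iodine cis to C14) from two commercial compounds.

## Other disconnections considered

Alternative 1: The cut removes the four C–O bonds of both oxiranes and leads to the achiral triene diol A1. In the forward step titanium, L-(+)-tartrate and an alkyl hydroperoxide would epoxidise both terminal allylic alcohols of A1 to give the bis-epoxy diol A2, while the central Z alkene, which is not allylic to a hydroxyl, stays. In its favour: four stereocentres and both oxiranes come from one operation on an achiral substrate, the same tartrate serves both ends, and double induction should raise the enantiomeric purity of the major isomer. Against it here: A2 is only the C8–C10/C1–C6 part, so the ten-membered ring, C6, C8 and the butenolide must all be made afterwards in the presence of two vinyl oxiranes; the C4=C5 end is a Z-trisubstituted allylic alcohol, a slow and less selective class. Comparison: on stereocentres per step Alternative 1 is the better plan (the chosen route needs steps 1, 23 and 25 for the same four centres), and its key step is far better precedented. The chosen plan is better on structure, because it solves the ring closure and C5/C6 together and introduces each oxirane only when nothing harsh follows. Overall step count should be similar.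

Alternative 2: The cut removes C6–C7 and O6–C12 and leads to the epoxy aldehyde enol triflate A3. In the forward step a Nozaki–Hiyama–Kishi reaction (CrCl2 with catalytic NiCl2) would turn the C7 triflate into an alkenylchromium species that adds to the C6 aldehyde; the chromium alkoxide would then acylate on the cis methyl ester to give A4, the C14 silyl ether of the target. In its favour: this is the best-precedented way to close ten-membered carbocycles, it forms ring and lactone together, and A4 is one deprotection from the target. Against it here: A3 carries both oxiranes, the allylic acetate and an α,β-epoxy aldehyde into a medium containing Lewis-acidic trivalent chromium; the alkenyl metal has an allylic acetate placed for elimination to an allene; and C6 would be set only by the conformation of the closing chain. Comparison: Alternative 2 is better on precedent for the ring size and on the length of the endgame, and equal in convergence. The chosen plan sets two stereocentres (C5 by chelation) instead of one and keeps every fragile group out of the ring closure, at the cost of six steps after it.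

Alternative 3: The cut removes C1–C2 and leads to the alkynyl aldehyde A5. In the forward step a zinc acetylide generated with Zn(OTf)2 and an amine would add to the tethered C1 aldehyde to give the ten-membered cycloalkyne A6; later the alkyne would be semi-reduced and the oxirane moved from C10–C14 to C1–C10 by a Payne rearrangement. In its favour: the Z geometry of C2=C3 is guaranteed by reduction inside the ring, the 4,5-oxirane is installed early by reliable epoxidation, and no late epoxidation of a sensitive diene is needed; on that last point it is better than the chosen plan. Against it here: this alkynylation is as unprecedented for a ten-membered ring as the chosen key step, the aldehyde is α-quaternary and hindered, the propargylic tertiary oxirane sits next to the reacting alkyne under Lewis-acidic zinc, and the Payne step needs attack at a fully substituted carbon. Comparison: both plans rest on a new ring closure, so they are equal on that count. The chosen one sets two stereocentres in it and reaches the target in fewer steps after the ring is closed; Alternative 3 needs semi-reduction, rearrangement, lactonisation and two acylations.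

Key step: step 19

Remark on the chemistry: ring atoms are numbered as in germacranolides (C1–C10 ring, C11–C13 on the lactone, C14 on C10, C15 on C4).

Remark on the chemistry: precursor 29 and product 30 of the key step were checked centre by centre against the target (C4 R and C8 S in both; C5 R and C6 S in 30; C9 trans to C2 across C1=C10; C2=C3 Z) and need no correction. What is repaired is the way to 29: the tertiary oxygen is etherified before glycol cleavage, the silyloxyfuran is made last, and C13 is acetylated before the 4,5-oxirane exists.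

Remark on the chemistry: face selection in both titanium–tartrate epoxidations is assigned by the usual rule for primary allylic alcohols (L-(+)-tartrate gives the (2S)-epoxy alcohol from an (E)-2-alken-1-ol), applied to 1 and 35.

Remark on the chemistry: C8 is set by oxazaborolidine reduction and not taken from a chiral C4 hydroxy diacid, because that would place a carboxyl carbon at C10, where the trisubstituted iodoalkene cannot be built in few steps.

## Steps

Step 1
Reactants: 1 (2Z)-3-methylpent-2-en-4-yn-1-ol
Product: 2 [(2S,3R)-3-ethynyl-3-methyloxiran-2-yl]methanol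
Conditions: Ti(OiPr)4 (10 mol%), diethyl L-(+)-tartrate (12 mol%), t-BuOOH, 4 Å MS, CH2Cl2, −20 °C
Reagents that add atoms: tert-butyl hydroperoxide, CC(C)(C)OO
Why: Sharpless asymmetric epoxidation of a primary allylic alcohol; with L-(+)-tartrate the oxygen should go to the face that gives (2S,3R)-2, which fixes the tertiary C–O centre that becomes C4 (R). The alkyne is inert.

Step 2
Reactants: 2 [(2S,3R)-3-ethynyl-3-methyloxiran-2-yl]methanol
Product: 4 (3S)-3-methylpent-1-en-4-yn-3-ol, via epoxy iodide 3 (not isolated)
Conditions: PPh3, I2, imidazole, Et2O–MeCN, 0 °C; then Zn dust, AcOH, EtOH, 0 °C to rt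
Reagents that add atoms: none
Why: Appel-type iodination of the primary alcohol, then zinc-mediated reductive β-elimination of the 2,3-epoxy iodide, unmasks the tertiary allylic alcohol. The C–O bond at the stereocentre is never broken, so its configuration is kept.

Step 3
Reactants: 4 (3S)-3-methylpent-1-en-4-yn-3-ol
Product: 5 (3S)-3-[(4-methoxybenzyl)oxy]-3-methylpent-1-en-4-yne
Conditions: NaH, 4-methoxybenzyl chloride, Bu4NI (cat.), DMF, 0 °C to rt
Reagents that add atoms: 4-methoxybenzyl chloride, COc1ccc(CCl)cc1
Why: Williamson etherification of the tertiary alkoxide; O-alkylation is much faster than C-alkylation of the acetylide. The ether is the chelating group of the key step.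

Step 4
Reactants: 5 (3S)-3-[(4-methoxybenzyl)oxy]-3-methylpent-1-en-4-yne
Product: 7 (2R)-2-[(4-methoxybenzyl)oxy]-2-methylbut-3-ynal, via vicinal diol 6 (not isolated)
Conditions: K2OsO4·2H2O (2 mol%), NaIO4, 2,6-lutidine, dioxane–H2O, rt
Reagents that add atoms: sodium periodate, [Na+].[O-]I(=O)(=O)=O
Why: Lemieux–Johnson oxidation of the only alkene; because the tertiary oxygen is already an ether, only the terminal glycol 6 is cleaved. The alkyne and the aryl ether are untouched, and the aldehyde has no α-hydrogen to lose.

Step 5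
Reactants: 8 ethyl 2-(hydroxymethyl)prop-2-enoate
Product: 9 ethyl 2-{[(tert-butyldimethylsilyl)oxy]methyl}prop-2-enoate
Conditions: t-BuMe2SiCl, imidazole, CH2Cl2, 0 °C to rt
Reagents that add atoms: tert-butyl(chloro)dimethylsilane, CC(C)(C)[Si](C)(C)Cl
Why: Standard silylation of a primary alcohol.

Step 6
Reactants: 9 ethyl 2-{[(tert-butyldimethylsilyl)oxy]methyl}prop-2-enoate
Product: 10 2-{[(tert-butyldimethylsilyl)oxy]methyl}prop-2-enoic acid
Conditions: LiOH, THF–H2O, 0 °C; then 1 M HCl to pH 4
Reagents that add atoms: lithium hydroxide, [Li+].[OH-]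
Why: Saponification of the ethyl ester; the primary silyl ether should survive cold hydroxide and brief mild acidification.

Step 7
Reactants: 11 prop-2-yn-1-ol; 12 allylmagnesium bromide
Product: 14 (2Z)-2-(iodomethylidene)pent-4-en-1-ol, via cyclic alkenylmagnesium alkoxide 13 (not isolated)
Conditions: 12 (2.5 equiv), CuI (5 mol%), Et2O, 0 °C to rt; then I2, THF, −78 to 0 °C
Reagents that add atoms: iodine, II
Why: Alkoxide-directed anti-carbomagnesiation of propargyl alcohol puts the allyl group on C10 and magnesium on C1 in the five-membered chelate 13. Iodinolysis with retention gives iodine cis to the hydroxymethyl group, which is the C1=C10 geometry of the target.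

Step 8
Reactants: 14 (2Z)-2-(iodomethylidene)pent-4-en-1-ol
Product: 15 tert-butyl{[(2Z)-2-(iodomethylidene)pent-4-en-1-yl]oxy}diphenylsilane
Conditions: t-BuPh2SiCl, imidazole, CH2Cl2, rt
Reagents that add atoms: tert-butyl(chloro)diphenylsilane, CC(C)(C)[Si](Cl)(c1ccccc1)c1ccccc1
Why: Standard silylation; the robust diphenylsilyl ether is kept on C14 until step 24.

Step 9
Reactants: 15 tert-butyl{[(2Z)-2-(iodomethylidene)pent-4-en-1-yl]oxy}diphenylsilane
Product: 17 (3Z)-3-{[(tert-butyldiphenylsilyl)oxy]methyl}-4-iodobut-3-enal, via vicinal diol 16 (not isolated)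
Conditions: K2OsO4·2H2O (2 mol%), NaIO4, 2,6-lutidine, dioxane–H2O, rt
Reagents that add atoms: sodium periodate, [Na+].[O-]I(=O)(=O)=O
Why: Lemieux–Johnson oxidation; the monosubstituted alkene is dihydroxylated much faster than the hindered, iodine-deactivated trisubstituted one. Buffered conditions keep the β,γ-unsaturated aldehyde from moving into conjugation.

Step 10
Reactants: 17 (3Z)-3-{[(tert-butyldiphenylsilyl)oxy]methyl}-4-iodobut-3-enal; 18 2-bromoprop-2-en-1-ol
Product: 20 rac-(5Z)-5-{[(tert-butyldiphenylsilyl)oxy]methyl}-6-iodo-2-methylidenehex-5-ene-1,3-diol, via dilithio reagent 19 (not isolated)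
Conditions: 18, t-BuLi (3 equiv per 18), Et2O, −78 to 0 °C; CeCl3, THF, −78 °C; then 17, −78 °C
Reagents that add atoms: none
Why: O-deprotonation and bromine–lithium exchange give 19, and its 1,2-addition forms C7–C8. Transmetalation to cerium should suppress enolisation of the aldehyde and iodine–lithium exchange at C1. The carbinol is formed without control and is reset in steps 12 and 13.

Step 11
Reactants: 20 rac-(5Z)-5-{[(tert-butyldiphenylsilyl)oxy]methyl}-6-iodo-2-methylidenehex-5-ene-1,3-diol; 10 2-{[(tert-butyldimethylsilyl)oxy]methyl}prop-2-enoic acid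
Product: 21 rac-(5Z)-5-{[(tert-butyldiphenylsilyl)oxy]methyl}-3-hydroxy-6-iodo-2-methylidenehex-5-en-1-yl 2-{[(tert-butyldimethylsilyl)oxy]methyl}prop-2-enoate
Conditions: N,N'-diisopropylcarbodiimide, DMAP (cat.), CH2Cl2, −20 °C
Reagents that add atoms: none
Why: Steglich esterification; at low temperature with one equivalent of acid the primary allylic hydroxyl (C6–OH) should react well ahead of the secondary one.

Step 12
Reactants: 21 rac-(5Z)-5-{[(tert-butyldiphenylsilyl)oxy]methyl}-3-hydroxy-6-iodo-2-methylidenehex-5-en-1-yl 2-{[(tert-butyldimethylsilyl)oxy]methyl}prop-2-enoate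
Product: 22 (5Z)-5-{[(tert-butyldiphenylsilyl)oxy]methyl}-6-iodo-2-methylidene-3-oxohex-5-en-1-yl 2-{[(tert-butyldimethylsilyl)oxy]methyl}prop-2-enoate
Conditions: Dess–Martin periodinane, NaHCO3, CH2Cl2, 0 °C
Reagents that add atoms: none
Why: Dess–Martin oxidation of the secondary allylic alcohol; neutral buffered conditions avoid isomerisation of the doubly activated C9 methylene.

Step 13
Reactants: 22 (5Z)-5-{[(tert-butyldiphenylsilyl)oxy]methyl}-6-iodo-2-methylidene-3-oxohex-5-en-1-yl 2-{[(tert-butyldimethylsilyl)oxy]methyl}prop-2-enoate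
Product: 23 (3S,5Z)-5-{[(tert-butyldiphenylsilyl)oxy]methyl}-3-hydroxy-6-iodo-2-methylidenehex-5-en-1-yl 2-{[(tert-butyldimethylsilyl)oxy]methyl}prop-2-enoate
Conditions: (R)-2-methyl-CBS-oxazaborolidine (0.2 equiv), catecholborane, PhMe, −78 °C
Reagents that add atoms: none
Why: Corey–Bakshi–Shibata reduction; the α-branched alkenyl group acts as the large substituent and the C9 methylene as the small one, so the (R)-catalyst should deliver hydride to give the (S)-carbinol (C8). Catecholborane at −78 °C avoids hydroboration and conjugate reduction.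

Step 14
Reactants: 23 (3S,5Z)-5-{[(tert-butyldiphenylsilyl)oxy]methyl}-3-hydroxy-6-iodo-2-methylidenehex-5-en-1-yl 2-{[(tert-butyldimethylsilyl)oxy]methyl}prop-2-enoate; 24 (2R)-2-methylbutanoic acid
Product: 25 (3S,5Z)-5-{[(tert-butyldiphenylsilyl)oxy]methyl}-6-iodo-2-methylidene-3-{[(2R)-2-methylbutanoyl]oxy}hex-5-en-1-yl 2-{[(tert-butyldimethylsilyl)oxy]methyl}prop-2-enoate
Conditions: N,N'-diisopropylcarbodiimide, DMAP (cat.), CH2Cl2, 0 °C
Reagents that add atoms: none
Why: Steglich esterification with retention at C8; with an α-alkyl acid and catalytic DMAP at 0 °C no epimerisation of the acyl stereocentre is expected.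

Step 15
Reactants: 25 (3S,5Z)-5-{[(tert-butyldiphenylsilyl)oxy]methyl}-6-iodo-2-methylidene-3-{[(2R)-2-methylbutanoyl]oxy}hex-5-en-1-yl 2-{[(tert-butyldimethylsilyl)oxy]methyl}prop-2-enoate
Product: 26 (1S,3Z)-1-[4-{[(tert-butyldimethylsilyl)oxy]methyl}-5-oxo-2,5-dihydrofuran-3-yl]-3-{[(tert-butyldiphenylsilyl)oxy]methyl}-4-iodobut-3-en-1-yl (2R)-2-methylbutanoate
Conditions: second-generation Hoveyda–Grubbs catalyst (10 mol%), PhMe (0.005 M), 80 °C, argon purge
Reagents that add atoms: none
Why: Ring-closing metathesis of the two 1,1-disubstituted alkenes closes the five-membered lactone and forms the tetrasubstituted C7=C11 alkene with loss of ethene. The iodoalkene is too hindered and deactivated to take part.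

Step 16
Reactants: 26 (1S,3Z)-1-[4-{[(tert-butyldimethylsilyl)oxy]methyl}-5-oxo-2,5-dihydrofuran-3-yl]-3-{[(tert-butyldiphenylsilyl)oxy]methyl}-4-iodobut-3-en-1-yl (2R)-2-methylbutanoate; 7 (2R)-2-[(4-methoxybenzyl)oxy]-2-methylbut-3-ynal
Product: 27 enyne aldehyde, (1S,3Z,7R)-1-[4-{[(tert-butyldimethylsilyl)oxy]methyl}-5-oxo-2,5-dihydrofuran-3-yl]-3-{[(tert-butyldiphenylsilyl)oxy]methyl}-7-[(4-methoxybenzyl)oxy]-7-methyl-8-oxooct-3-en-5-yn-1-yl (2R)-2-methylbutanoate
Conditions: Pd(PPh3)2Cl2 (5 mol%), CuI (10 mol%), Et3N, THF, rt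
Reagents that add atoms: none
Why: Sonogashira coupling forms C1–C2 with retention of the iodoalkene geometry. The aldehyde has no α-hydrogen and tolerates the tertiary amine.

Step 17
Reactants: 27 enyne aldehyde
Product: 28 dienyl aldehyde, (1S,3Z,5Z,7R)-1-[4-{[(tert-butyldimethylsilyl)oxy]methyl}-5-oxo-2,5-dihydrofuran-3-yl]-3-{[(tert-butyldiphenylsilyl)oxy]methyl}-7-[(4-methoxybenzyl)oxy]-7-methyl-8-oxoocta-3,5-dien-1-yl (2R)-2-methylbutanoate
Conditions: H2 (1 atm), Pd/CaCO3 poisoned with Pb(OAc)2, quinoline, EtOAc, rt
Reagents that add atoms: none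
Why: Lindlar semi-hydrogenation adds hydrogen cis to the alkyne and gives the Z C2=C3 alkene. The alkyne sits next to a quaternary carbon, so the reaction is stopped at one equivalent; the tetrasubstituted lactone alkene is not reduced.

Step 18
Reactants: 28 dienyl aldehyde
Product: 29 silyloxyfuran aldehyde, (1S,3Z,5Z,7R)-1-[5-[(tert-butyldimethylsilyl)oxy]-4-{[(tert-butyldimethylsilyl)oxy]methyl}furan-3-yl]-3-{[(tert-butyldiphenylsilyl)oxy]methyl}-7-[(4-methoxybenzyl)oxy]-7-methyl-8-oxoocta-3,5-dien-1-yl (2R)-2-methylbutanoate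
Conditions: t-BuMe2SiOTf (1.3 equiv), Et3N (3 equiv), CH2Cl2, −78 °C, 30 min; cold aq. NaHCO3; used at once
Reagents that add atoms: tert-butyldimethylsilyl trifluoromethanesulfonate, CC(C)(C)[Si](C)(C)OS(=O)(=O)C(F)(F)F
Why: Soft enolisation: the amine removes a C6 hydrogen and O-silylation gives the aromatic 2-silyloxyfuran. The aldehyde cannot enolise; excess amine, low temperature and short time are meant to keep the silyl triflate from promoting an unchelated aldol.

Step 19
Reactants: 29 silyloxyfuran aldehyde
Product: 30 (1(10)Z,2Z,4R,5R,6S,8S)-13-[(tert-butyldimethylsilyl)oxy]-14-[(tert-butyldiphenylsilyl)oxy]-5-hydroxy-4-[(4-methoxybenzyl)oxy]-8-{[(2R)-2-methylbutanoyl]oxy}germacra-1(10),2,7(11)-trien-12,6-olide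
Conditions: MgBr2·OEt2 (3 equiv), CH2Cl2 (0.001 M, slow addition of 29), −78 to −20 °C; pH 7 buffer
Reagents that add atoms: none
Why: Proposed new method: MgBr2 should bind the aldehyde oxygen and the C4 ether oxygen of 29 in a five-membered chelate, which activates C5 and fixes the C4–C5 rotamer; the furan then attacks through its unsubstituted γ-carbon C6 in an open transition state, and loss of the silyl group restores the C7=C11 butenolide, the closest known reaction type being the intermolecular chelation-controlled vinylogous Mukaiyama aldol addition of 2-silyloxyfurans to α-alkoxy aldehydes and its intramolecular use for five- to seven-membered carbocycles. The ten-membered carbocycle is closed by C5–C6 bond formation in the 10-exo-trig mode under high dilution, helped by three rigid units in the chain (furan, trisubstituted C1=C10, Z C2=C3). C5 is controlled by the chelate: the nucleophile approaches the carbonyl face that carries the small C15 methyl group and not the C3 alkenyl chain, which gives 5R with C4–O and C5–O syn. C6 is controlled by the tether and by C8: with the C8–H bond in the furan plane the chain should reach the chelated aldehyde from one furan face only, giving 6S, but this is the less secure of the two. γ- over α-attack is secured because the α-carbon C11 is fully substituted. The step needs both facial selectivities and must not ionise the furylic C8 ester or expel the C13 oxygen, hence the mild divalent-magnesium Lewis acid, the low temperature and a silyl ether (not an acetate) at C13; the aldehyde has no α-hydrogen, so C4 cannot epimerise.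

Step 20
Reactants: 30 macrocyclic C5 carbinol
Product: 31 (1(10)Z,2Z,4R,5R,6S,8S)-14-[(tert-butyldiphenylsilyl)oxy]-5,13-dihydroxy-4-[(4-methoxybenzyl)oxy]-8-{[(2R)-2-methylbutanoyl]oxy}germacra-1(10),2,7(11)-trien-12,6-olide
Conditions: HF·pyridine, pyridine, THF, 0 °C
Reagents that add atoms: none
Why: Buffered fluoride cleaves the primary dimethylsilyl ether much faster than the diphenylsilyl ether. No oxirane is present yet.

Step 21
Reactants: 31 C13 alcohol
Product: 32 (1(10)Z,2Z,4R,5R,6S,8S)-13-acetoxy-14-[(tert-butyldiphenylsilyl)oxy]-5-hydroxy-4-[(4-methoxybenzyl)oxy]-8-{[(2R)-2-methylbutanoyl]oxy}germacra-1(10),2,7(11)-trien-12,6-olide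
Conditions: Ac2O (1.2 equiv), pyridine, CH2Cl2, 0 °C
Reagents that add atoms: acetic anhydride, CC(=O)OC(C)=O
Why: Acetylation of the primary allylic hydroxyl; the secondary C5 hydroxyl lies between the quaternary C4 and the ring carbon C6 and should react far more slowly without DMAP.

Step 22
Reactants: 32 C13 acetate
Product: 33 (1(10)Z,2Z,4R,5R,6S,8S)-13-acetoxy-14-[(tert-butyldiphenylsilyl)oxy]-4,5-dihydroxy-8-{[(2R)-2-methylbutanoyl]oxy}germacra-1(10),2,7(11)-trien-12,6-olide
Conditions: DDQ (1.5 equiv), CH2Cl2–pH 7 buffer (10:1), 0 °C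
Reagents that add atoms: none
Why: Oxidative cleavage of the 4-methoxybenzyl ether by hydride abstraction and hydrolysis of the oxocarbenium ion. The wet buffered medium is meant to favour water over the C5 hydroxyl as the trap; a benzylidene acetal, if formed, would be hydrolysed under mild acid.

Step 23
Reactants: 33 C4,C5-diol
Product: 34 (1(10)Z,2Z,4R,5S,6S,8S)-13-acetoxy-14-[(tert-butyldiphenylsilyl)oxy]-4,5-epoxy-8-{[(2R)-2-methylbutanoyl]oxy}germacra-1(10),2,7(11)-trien-12,6-olide
Conditions: PPh3, diisopropyl azodicarboxylate, PhMe, 0 to 60 °C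
Reagents that add atoms: none
Why: Mitsunobu cyclodehydration: phosphorus activates the less hindered secondary C5 hydroxyl and the tertiary C4 oxygen displaces it in a 3-exo-tet closure with inversion at C5. This turns the syn diol into the oxirane with C3 and C6 cis (5S) under non-basic conditions.

Step 24
Reactants: 34 4,5-epoxide
Product: 35 (1(10)Z,2Z,4R,5S,6S,8S)-13-acetoxy-4,5-epoxy-14-hydroxy-8-{[(2R)-2-methylbutanoyl]oxy}germacra-1(10),2,7(11)-trien-12,6-olide
Conditions: Bu4NF, AcOH (1:1), THF, 0 °C to rt
Reagents that add atoms: none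
Why: Fluoride desilylation buffered with acetic acid; the near-neutral medium should spare the acetate, the ester, the lactone γ-hydrogen and the dienyl oxirane.

Step 25
Reactants: 35 C14 allylic alcohol
Product: 36 (1R,2Z,4R,5S,6S,8S,10S)-13-acetoxy-1,10:4,5-diepoxy-14-hydroxy-8-{[(2R)-2-methylbutanoyl]oxy}germacra-2,7(11)-dien-12,6-olide
Conditions: Ti(OiPr)4 (1.0 equiv), diethyl L-(+)-tartrate (1.2 equiv), t-BuOOH, 4 Å MS, CH2Cl2, −25 °C
Reagents that add atoms: tert-butyl hydroperoxide, CC(C)(C)OO
Why: Sharpless asymmetric epoxidation directed by the C14 hydroxyl; only C1=C10 is allylic to it, and L-(+)-tartrate should deliver oxygen to the face that gives 1R,10S. The syn addition keeps C9 and C2 trans on the new oxirane.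

## Compound list

1 | (2Z)-3-methylpent-2-en-4-yn-1-ol | C#C/C(C)=C\CO | starting material
2 | [(2S,3R)-3-ethynyl-3-methyloxiran-2-yl]methanol | OC[C@@H]1O[C@]1(C)C#C | intermediate
3 | (2R,3R)-2-ethynyl-3-(iodomethyl)-2-methyloxirane (not isolated) | IC[C@@H]1O[C@]1(C)C#C | intermediate
4 | (3S)-3-methylpent-1-en-4-yn-3-ol | C#C[C@@](C)(O)C=C | intermediate
5 | (3S)-3-[(4-methoxybenzyl)oxy]-3-methylpent-1-en-4-yne | C#C[C@@](C)(OCc1ccc(OC)cc1)C=C | intermediate
6 | (3R)-3-[(4-methoxybenzyl)oxy]-3-methylpent-4-yne-1,2-diol, both C2 epimers (not isolated) | C#C[C@@](C)(OCc1ccc(OC)cc1)C(O)CO | intermediate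
7 | (2R)-2-[(4-methoxybenzyl)oxy]-2-methylbut-3-ynal | C#C[C@@](C)(OCc1ccc(OC)cc1)C=O | intermediate
8 | ethyl 2-(hydroxymethyl)prop-2-enoate | C=C(CO)C(=O)OCC | starting material
9 | ethyl 2-{[(tert-butyldimethylsilyl)oxy]methyl}prop-2-enoate | C=C(CO[Si](C)(C)C(C)(C)C)C(=O)OCC | intermediate
10 | 2-{[(tert-butyldimethylsilyl)oxy]methyl}prop-2-enoic acid | C=C(CO[Si](C)(C)C(C)(C)C)C(=O)O | intermediate
11 | prop-2-yn-1-ol | C#CCO | starting material
12 | allylmagnesium bromide | C=CC[Mg]Br | starting material
13 | 4-(prop-2-en-1-yl)-2,5-dihydro-1,2-oxamagnesole, cyclic alkenylmagnesium alkoxide (not isolated) | C=CCC1=C[Mg]OC1 | intermediate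
14 | (2Z)-2-(iodomethylidene)pent-4-en-1-ol | OC/C(CC=C)=C\I | intermediate
15 | tert-butyl{[(2Z)-2-(iodomethylidene)pent-4-en-1-yl]oxy}diphenylsilane | C=CC/C(CO[Si](c1ccccc1)(c1ccccc1)C(C)(C)C)=C/I | intermediate
16 | rac-(4Z)-4-{[(tert-butyldiphenylsilyl)oxy]methyl}-5-iodopent-4-ene-1,2-diol (not isolated) | OCC(O)C/C(CO[Si](c1ccccc1)(c1ccccc1)C(C)(C)C)=C/I | intermediate
17 | (3Z)-3-{[(tert-butyldiphenylsilyl)oxy]methyl}-4-iodobut-3-enal | O=CC/C(CO[Si](c1ccccc1)(c1ccccc1)C(C)(C)C)=C/I | intermediate
18 | 2-bromoprop-2-en-1-ol | C=C(Br)CO | starting material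
19 | lithium 2-lithioprop-2-en-1-olate (not isolated) | C=C([Li])CO[Li] | intermediate
20 | rac-(5Z)-5-{[(tert-butyldiphenylsilyl)oxy]methyl}-6-iodo-2-methylidenehex-5-ene-1,3-diol | C=C(CO)C(O)C/C(CO[Si](c1ccccc1)(c1ccccc1)C(C)(C)C)=C/I | intermediate
21 | rac-(5Z)-5-{[(tert-butyldiphenylsilyl)oxy]methyl}-3-hydroxy-6-iodo-2-methylidenehex-5-en-1-yl 2-{[(tert-butyldimethylsilyl)oxy]methyl}prop-2-enoate | C=C(CO[Si](C)(C)C(C)(C)C)C(=O)OCC(=C)C(O)C/C(CO[Si](c1ccccc1)(c1ccccc1)C(C)(C)C)=C/I | intermediate
22 | (5Z)-5-{[(tert-butyldiphenylsilyl)oxy]methyl}-6-iodo-2-methylidene-3-oxohex-5-en-1-yl 2-{[(tert-butyldimethylsilyl)oxy]methyl}prop-2-enoate | C=C(CO[Si](C)(C)C(C)(C)C)C(=O)OCC(=C)C(=O)C/C(CO[Si](c1ccccc1)(c1ccccc1)C(C)(C)C)=C/I | intermediate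
23 | (3S,5Z)-5-{[(tert-butyldiphenylsilyl)oxy]methyl}-3-hydroxy-6-iodo-2-methylidenehex-5-en-1-yl 2-{[(tert-butyldimethylsilyl)oxy]methyl}prop-2-enoate | O[C@@H](C/C(CO[Si](c1ccccc1)(c1ccccc1)C(C)(C)C)=C/I)C(=C)COC(=O)C(=C)CO[Si](C)(C)C(C)(C)C | intermediate
24 | (2R)-2-methylbutanoic acid | CC[C@@H](C)C(=O)O | starting material
25 | (3S,5Z)-5-{[(tert-butyldiphenylsilyl)oxy]methyl}-6-iodo-2-methylidene-3-{[(2R)-2-methylbutanoyl]oxy}hex-5-en-1-yl 2-{[(tert-butyldimethylsilyl)oxy]methyl}prop-2-enoate | CC[C@@H](C)C(=O)O[C@@H](C/C(CO[Si](c1ccccc1)(c1ccccc1)C(C)(C)C)=C/I)C(=C)COC(=O)C(=C)CO[Si](C)(C)C(C)(C)C | intermediate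
26 | (1S,3Z)-1-[4-{[(tert-butyldimethylsilyl)oxy]methyl}-5-oxo-2,5-dihydrofuran-3-yl]-3-{[(tert-butyldiphenylsilyl)oxy]methyl}-4-iodobut-3-en-1-yl (2R)-2-methylbutanoate | CC[C@@H](C)C(=O)O[C@@H](C/C(CO[Si](c1ccccc1)(c1ccccc1)C(C)(C)C)=C/I)C1=C(CO[Si](C)(C)C(C)(C)C)C(=O)OC1 | intermediate
27 | (1S,3Z,7R)-1-[4-{[(tert-butyldimethylsilyl)oxy]methyl}-5-oxo-2,5-dihydrofuran-3-yl]-3-{[(tert-butyldiphenylsilyl)oxy]methyl}-7-[(4-methoxybenzyl)oxy]-7-methyl-8-oxooct-3-en-5-yn-1-yl (2R)-2-methylbutanoate | CC[C@@H](C)C(=O)O[C@@H](C/C(CO[Si](c1ccccc1)(c1ccccc1)C(C)(C)C)=C/C#C[C@@](C)(OCc1ccc(OC)cc1)C=O)C1=C(CO[Si](C)(C)C(C)(C)C)C(=O)OC1 | intermediate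
28 | (1S,3Z,5Z,7R)-1-[4-{[(tert-butyldimethylsilyl)oxy]methyl}-5-oxo-2,5-dihydrofuran-3-yl]-3-{[(tert-butyldiphenylsilyl)oxy]methyl}-7-[(4-methoxybenzyl)oxy]-7-methyl-8-oxoocta-3,5-dien-1-yl (2R)-2-methylbutanoate | CC[C@@H](C)C(=O)O[C@@H](C/C(CO[Si](c1ccccc1)(c1ccccc1)C(C)(C)C)=C/C=C\[C@@](C)(OCc1ccc(OC)cc1)C=O)C1=C(CO[Si](C)(C)C(C)(C)C)C(=O)OC1 | intermediate
29 | (1S,3Z,5Z,7R)-1-[5-[(tert-butyldimethylsilyl)oxy]-4-{[(tert-butyldimethylsilyl)oxy]methyl}furan-3-yl]-3-{[(tert-butyldiphenylsilyl)oxy]methyl}-7-[(4-methoxybenzyl)oxy]-7-methyl-8-oxoocta-3,5-dien-1-yl (2R)-2-methylbutanoate | CC[C@@H](C)C(=O)O[C@@H](C/C(CO[Si](c1ccccc1)(c1ccccc1)C(C)(C)C)=C/C=C\[C@@](C)(OCc1ccc(OC)cc1)C=O)c1coc(O[Si](C)(C)C(C)(C)C)c1CO[Si](C)(C)C(C)(C)C | intermediate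
30 | (1(10)Z,2Z,4R,5R,6S,8S)-13-[(tert-butyldimethylsilyl)oxy]-14-[(tert-butyldiphenylsilyl)oxy]-5-hydroxy-4-[(4-methoxybenzyl)oxy]-8-{[(2R)-2-methylbutanoyl]oxy}germacra-1(10),2,7(11)-trien-12,6-olide | CC[C@@H](C)C(=O)O[C@H]1C/C(CO[Si](c2ccccc2)(c2ccccc2)C(C)(C)C)=C/C=C\[C@@](C)(OCc2ccc(OC)cc2)[C@H](O)[C@H]2OC(=O)C(CO[Si](C)(C)C(C)(C)C)=C12 | intermediate
31 | (1(10)Z,2Z,4R,5R,6S,8S)-14-[(tert-butyldiphenylsilyl)oxy]-5,13-dihydroxy-4-[(4-methoxybenzyl)oxy]-8-{[(2R)-2-methylbutanoyl]oxy}germacra-1(10),2,7(11)-trien-12,6-olide | CC[C@@H](C)C(=O)O[C@H]1C/C(CO[Si](c2ccccc2)(c2ccccc2)C(C)(C)C)=C/C=C\[C@@](C)(OCc2ccc(OC)cc2)[C@H](O)[C@H]2OC(=O)C(CO)=C12 | intermediate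
32 | (1(10)Z,2Z,4R,5R,6S,8S)-13-acetoxy-14-[(tert-butyldiphenylsilyl)oxy]-5-hydroxy-4-[(4-methoxybenzyl)oxy]-8-{[(2R)-2-methylbutanoyl]oxy}germacra-1(10),2,7(11)-trien-12,6-olide | CC[C@@H](C)C(=O)O[C@H]1C/C(CO[Si](c2ccccc2)(c2ccccc2)C(C)(C)C)=C/C=C\[C@@](C)(OCc2ccc(OC)cc2)[C@H](O)[C@H]2OC(=O)C(COC(C)=O)=C12 | intermediate
33 | (1(10)Z,2Z,4R,5R,6S,8S)-13-acetoxy-14-[(tert-butyldiphenylsilyl)oxy]-4,5-dihydroxy-8-{[(2R)-2-methylbutanoyl]oxy}germacra-1(10),2,7(11)-trien-12,6-olide | CC[C@@H](C)C(=O)O[C@H]1C/C(CO[Si](c2ccccc2)(c2ccccc2)C(C)(C)C)=C/C=C\[C@@](C)(O)[C@H](O)[C@H]2OC(=O)C(COC(C)=O)=C12 | intermediate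
34 | (1(10)Z,2Z,4R,5S,6S,8S)-13-acetoxy-14-[(tert-butyldiphenylsilyl)oxy]-4,5-epoxy-8-{[(2R)-2-methylbutanoyl]oxy}germacra-1(10),2,7(11)-trien-12,6-olide | CC[C@@H](C)C(=O)O[C@H]1C/C(CO[Si](c2ccccc2)(c2ccccc2)C(C)(C)C)=C/C=C\[C@@]2(C)O[C@H]2[C@H]2OC(=O)C(COC(C)=O)=C12 | intermediate
35 | (1(10)Z,2Z,4R,5S,6S,8S)-13-acetoxy-4,5-epoxy-14-hydroxy-8-{[(2R)-2-methylbutanoyl]oxy}germacra-1(10),2,7(11)-trien-12,6-olide | CC[C@@H](C)C(=O)O[C@H]1C/C(CO)=C/C=C\[C@@]2(C)O[C@H]2[C@H]2OC(=O)C(COC(C)=O)=C12 | intermediate
36 | (1R,2Z,4R,5S,6S,8S,10S)-13-acetoxy-1,10:4,5-diepoxy-14-hydroxy-8-{[(2R)-2-methylbutanoyl]oxy}germacra-2,7(11)-dien-12,6-olide (CNP0108300.1) | CC[C@@H](C)C(=O)O[C@H]1C[C@@]2(CO)O[C@@H]2/C=C\[C@@]2(C)O[C@H]2[C@H]2OC(=O)C(COC(C)=O)=C12 | target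

## Step count and least certain steps

Total step count: 25. Longest linear sequence: 19 steps (from 11 through steps 7 to 25). The branch from 1 joins at step 16 after four steps, and the branch from 8 joins at step 11 after two steps.

Step 19 (key step, new method). What may go wrong: intermolecular aldol addition could outrun the ten-membered closure; the furan face may be selected poorly, so that C6 comes out mixed; and the Lewis acid could ionise the furylic C8 ester.

Step 18. What may go wrong: the silyl triflate may promote an unchelated aldol or oligomerisation before 29 can be isolated, and the silyloxyfuran may hydrolyse on work-up. Fallback: no isolation and no silyl triflate. Starting from 28, the aldehyde would first be complexed with MgBr2·OEt2; Et3N and Me3SiCl would then be added at −40 °C so that the transient trimethylsilyloxyfuran, F1, forms next to the already chelated aldehyde and is consumed as it forms. This joins the route at 30.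

Step 15. What may go wrong: metathesis may stall at the tetrasubstituted alkene next to the branched C8 ester, and the acrylate may dimerise instead. Fallback: change the order of ring closure and acylation. Starting from 23, the free allylic hydroxyl (a smaller and metathesis-assisting neighbour) would be kept during ring closure, giving the hydroxy butenolide, F2; esterification with 24 as in step 14 then rejoins the route at 26.

Step 23. What may go wrong: the phosphorane may ionise at the tertiary dienylic C4–O bond, with loss of configuration; elimination across C5–C6 to an alkylidene butenolide or retro-aldol cleavage may be triggered by the basic betaine. Fallback: separate activation from closure, so that the leaving group sits on C5 before the C4 oxygen is freed. Starting from 32, sulfonylation with Ms2O in pyridine at 0 °C would give the C5 mesylate, F3. DDQ as in step 22 would give the C4-hydroxy C5-mesylate, F4, and brief treatment with Cs2CO3 in MeCN at 0 °C would close the oxirane with inversion, rejoining the route at 34.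

Step 25. What may go wrong: the titanium alkoxide may open the dienyl 4,5-oxirane, and the sense of tartrate control may be opposed by the ring conformation. Fallback: substrate control without a Lewis acid. Starting from 35, a buffered peracid (3-chloroperbenzoic acid, NaHCO3, CH2Cl2, −20 °C) would epoxidise the hydroxyl-bearing, more electron-rich C1=C10 alkene from the outer face of the ten-membered ring and arrive at 36. The face would have to be checked, and no new compound is involved.

## Further compounds

F1 | step 18 | trimethylsilyloxyfuran analogue of 29 (not isolated) | CC[C@@H](C)C(=O)O[C@@H](C/C(CO[Si](c1ccccc1)(c1ccccc1)C(C)(C)C)=C/C=C\[C@@](C)(OCc1ccc(OC)cc1)C=O)c1coc(O[Si](C)(C)C)c1CO[Si](C)(C)C(C)(C)C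
F2 | step 15 | 3-{[(tert-butyldimethylsilyl)oxy]methyl}-4-[(1S,3Z)-3-{[(tert-butyldiphenylsilyl)oxy]methyl}-1-hydroxy-4-iodobut-3-en-1-yl]furan-2(5H)-one | O[C@@H](C/C(CO[Si](c1ccccc1)(c1ccccc1)C(C)(C)C)=C/I)C1=C(CO[Si](C)(C)C(C)(C)C)C(=O)OC1
F3 | step 23 | C5 methanesulfonate of 32 | CC[C@@H](C)C(=O)O[C@H]1C/C(CO[Si](c2ccccc2)(c2ccccc2)C(C)(C)C)=C/C=C\[C@@](C)(OCc2ccc(OC)cc2)[C@H](OS(C)(=O)=O)[C@H]2OC(=O)C(COC(C)=O)=C12
F4 | step 23 | C4-hydroxy C5-methanesulfonate | CC[C@@H](C)C(=O)O[C@H]1C/C(CO[Si](c2ccccc2)(c2ccccc2)C(C)(C)C)=C/C=C\[C@@](C)(O)[C@H](OS(C)(=O)=O)[C@H]2OC(=O)C(COC(C)=O)=C12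
F0 | step 25 | none | none
A1 | alternative 1 | (2Z,4Z,6Z)-2-(2-{[tert-butyl(dimethyl)silyl]oxy}ethyl)-6-methylocta-2,4,6-triene-1,8-diol | OC/C(CCO[Si](C)(C)C(C)(C)C)=C\C=C/C(C)=C\CO
A2 | alternative 1 | Z-ene bis-epoxy diol (1R,4R,5S,10S; C8–C10, C1–C6, C14, C15) | OC[C@]1(CCO[Si](C)(C)C(C)(C)C)O[C@@H]1/C=C\[C@@]1(C)O[C@H]1CO
A3 | alternative 2 | 6,7-seco C6 epoxy aldehyde with C7 enol triflate cis to the C12 methyl ester | CC[C@@H](C)C(=O)O[C@@H](C[C@@]1(CO[Si](C)(C)C(C)(C)C)O[C@@H]1/C=C\[C@@]1(C)O[C@H]1C=O)/C(OS(=O)(=O)C(F)(F)F)=C(\COC(C)=O)C(=O)OC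
A4 | alternative 2 | C14 tert-butyldimethylsilyl ether of 36 | CC[C@@H](C)C(=O)O[C@H]1C[C@@]2(CO[Si](C)(C)C(C)(C)C)O[C@@H]2/C=C\[C@@]2(C)O[C@H]2[C@H]2OC(=O)C(COC(C)=O)=C12
A5 | alternative 3 | 1,2-seco alkynyl aldehyde (C1 aldehyde on the spiro-oxirane carbon C10, C2 terminal alkyne, open methyl ester) | CC(C)(C)[Si](C)(C)O[C@@H](C[C@]2(C=O)CO2)/C(=C(\CO[Si](C)(C)C(C)(C)C)C(=O)OC)[C@H](O[Si](CC)(CC)CC)[C@@H]1O[C@]1(C)C#C
A6 | alternative 3 | ten-membered cycloalkyne epoxy alcohol | CC(C)(C)[Si](C)(C)O[C@H]1C[C@@]2(CO2)[C@H](O)C#C[C@@]2(C)O[C@H]2[C@@H](O[Si](CC)(CC)CC)/C1=C(/CO[Si](C)(C)C(C)(C)C)C(=O)OC
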